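**Retrosynthetic overview**

1. Numbering: ring A is the 14-membered carbocycle C1 (ring-fusion CH), C2 (lactone O–CH), C3=C4, C5, C6 (OAc), C7=C8, C9, C10 (OAc), C11=C12, C13, C14; ring B is the lactone C1–C2–O–C16(=O)–C15 with exocyclic C17H2. The strategy rests on the unit C10(O)–C11H=C12(CH3)–C13H2–C14, which is the 1,4-adduct of a C14 carbanion with a C10–C11 oxirane carrying an isopropenyl group (C12=C13) on C11.
2. Ring A is closed last, at C13–C14, by zerovalent-palladium ionisation of that vinyl epoxide in a seco-lactone bearing C14H(SO2Ph)2; desulfonylation, C17 methylenation and acetylation follow.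
3. Ring B is formed first, as a butenolide from a C2 γ-hydroxy ynoate (enal + methyl propiolate), followed by anti Michael addition of bis(phenylsulfonyl)methane at C1.
4. The vinyl epoxide comes from an (E)-C10=C11 allylic (S)-carbinol at C12 by Sharpless epoxidation, oxidation and Wittig methylenation; C3=C4 comes from carboalumination and C6 from catalytic propargylation of a C6–C13 dienal.
5. C9–C10 is made by allyl–alkenyl Suzuki coupling of a prenyl-acetate-derived C6–C9 bromide with an alkenylboronate from (S)-but-3-yn-2-ol.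

Key step: step 19

Assumption: the sense of induction quoted for the two catalyst-controlled carbonyl additions (steps 8 and 12) is taken by analogy with simple aryl and alkenyl aldehydes; if a Mosher analysis shows the opposite sense, the antipodal catalyst is used and nothing else changes.

**Route**

Step 1
Reactants: 1 prenyl acetate (3-methylbut-2-en-1-yl acetate)
Product: 2 (2E)-4-hydroxy-3-methylbut-2-en-1-yl acetate
Conditions: SeO2 (cat.), t-BuOOH, salicylic acid (cat.), CH2Cl2, rt
Reagents that add atoms: tert-butyl hydroperoxide, CC(C)(C)OO (oxygen relayed by SeO2, O=[Se]=O)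
Why: Riley allylic oxidation (ene reaction then [2,3]-shift) attacks the methyl group trans to the CH2OAc chain of the trisubstituted olefin, so the future C9 is oxygenated with the E geometry of C7=C8 fixed.

Step 2
Reactants: 2 (2E)-4-hydroxy-3-methylbut-2-en-1-yl acetate
Product: 3 (2E)-4-bromo-3-methylbut-2-en-1-yl acetate
Conditions: CBr4, PPh3, CH2Cl2, 0 °C
Reagents that add atoms: carbon tetrabromide, BrC(Br)(Br)Br
Why: Appel bromination of the primary allylic alcohol proceeds by SN2 displacement under neutral conditions, without allylic transposition and without touching the acetate.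

Step 3
Reactants: 4 (S)-but-3-yn-2-ol
Product: 5 (S)-(but-3-yn-2-yloxy)triethylsilane
Conditions: Et3SiCl, imidazole, CH2Cl2, 0 °C
Reagents that add atoms: chlorotriethylsilane, CC[Si](Cl)(CC)CC
Why: Imidazole-promoted O-silylation masks the future C12 carbinol with a group that can later be removed in the presence of a tert-butyldimethylsilyl ether; the stereocentre is not involved.

Step 4
Reactants: 5 (S)-(but-3-yn-2-yloxy)triethylsilane
Product: 6 triethyl{[(2S,3E)-4-(4,4,5,5-tetramethyl-1,3,2-dioxaborolan-2-yl)but-3-en-2-yl]oxy}silane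
Conditions: pinacolborane, Cp2Zr(H)Cl (5 mol%), Et3N (10 mol%), neat, 60 °C
Reagents that add atoms: pinacolborane, [H]B1OC(C)(C)C(C)(C)O1
Why: Cp2Zr(H)Cl-catalysed hydroboration adds H–B syn across the terminal alkyne with boron at the terminus, giving the (E)-alkenylboronate that will become C10=C11.

Step 5
Reactants: 3 (2E)-4-bromo-3-methylbut-2-en-1-yl acetate; 6 triethyl{[(2S,3E)-4-(4,4,5,5-tetramethyl-1,3,2-dioxaborolan-2-yl)but-3-en-2-yl]oxy}silane
Product: 7 (2E,5E,7S)-3-methyl-7-(triethylsilyloxy)octa-2,5-dien-1-yl acetate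
Conditions: Pd(PPh3)4 (5 mol%), K3PO4 (aq.), THF, 45 °C
Reagents that add atoms: none
Why: Suzuki–Miyaura allyl–alkenyl coupling forms C9–C10 at the unsubstituted allyl terminus with retention of both olefin geometries, since the allylic bromide ionises far faster than the allylic acetate when one equivalent of 6 is used (any acetate lost to the aqueous base converges in step 6).

Step 6
Reactants: 7 (2E,5E,7S)-3-methyl-7-(triethylsilyloxy)octa-2,5-dien-1-yl acetate
Product: 8 (2E,5E,7S)-3-methyl-7-(triethylsilyloxy)octa-2,5-dien-1-ol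
Conditions: K2CO3 (cat.), MeOH, 0 °C
Reagents that add atoms: none
Why: Base-catalysed transesterification removes the acetate while the secondary triethylsilyl ether is stable to cold carbonate in methanol.

Step 7
Reactants: 8 (2E,5E,7S)-3-methyl-7-(triethylsilyloxy)octa-2,5-dien-1-ol
Product: 9 (2E,5E,7S)-3-methyl-7-(triethylsilyloxy)octa-2,5-dienal
Conditions: MnO2, CH2Cl2, rt
Reagents that add atoms: none
Why: MnO2 oxidises the primary allylic alcohol selectively under neutral conditions, so the skipped diene should not move into conjugation and the E enal geometry is kept.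

Step 8
Reactants: 9 (2E,5E,7S)-3-methyl-7-(triethylsilyloxy)octa-2,5-dienal; 10 allenylboronic acid pinacol ester
Product: 12 (4S,5E,8E,10S)-6-methyl-10-(triethylsilyloxy)undeca-5,8-dien-1-yn-4-ol, via pinacol borate ester 11 (not isolated)
Conditions: (S)-3,3'-bis(2,4,6-triisopropylphenyl)-1,1'-binaphthyl-2,2'-diyl hydrogen phosphate (5 mol%), 4 Å MS, toluene, −20 °C; then H2O
Reagents that add atoms: none
Why: Chiral-phosphoric-acid-catalysed propargylation with the allenylboronate goes through a closed six-membered SE2' transition state in which the catalyst should direct attack to the Si face of the enal, setting C6 as S (the (R)-acid gives R carbinols with aryl aldehydes).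

Step 9
Reactants: 12 (4S,5E,8E,10S)-6-methyl-10-(triethylsilyloxy)undeca-5,8-dien-1-yn-4-ol
Product: 13 tert-butyldimethyl{[(4S,5E,8E,10S)-6-methyl-10-(triethylsilyloxy)undeca-5,8-dien-1-yn-4-yl]oxy}silane
Conditions: t-BuMe2SiCl, imidazole, DMF, rt
Reagents that add atoms: tert-butyldimethylsilyl chloride, CC(C)(C)[Si](C)(C)Cl
Why: Standard silylation protects the C6 carbinol with a group more robust than the C12 triethylsilyl ether, without touching the stereocentre.

Step 10
Reactants: 13 tert-butyldimethyl{[(4S,5E,8E,10S)-6-methyl-10-(triethylsilyloxy)undeca-5,8-dien-1-yn-4-yl]oxy}silane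
Product: 16 (2E,5S,6E,9E,11S)-5-(tert-butyldimethylsilyloxy)-3,7-dimethyl-11-(triethylsilyloxy)dodeca-2,6,9-trien-1-ol, via alkenyldimethylalane 14 (not isolated), via lithium alkenylalanate 15 (not isolated)
Conditions: Me3Al, Cp2ZrCl2 (25 mol%), CH2Cl2, 0 °C to rt; evaporate; n-BuLi, THF/hexane, −78 °C; (CH2O)n, −78 °C to rt; then H2O (KNaC4H4O6)
Reagents that add atoms: trimethylaluminium, C[Al](C)C; paraformaldehyde (as formaldehyde), C=O
Why: Negishi zirconium-catalysed carboalumination adds methyl and aluminium syn across the terminal alkyne with aluminium at the terminus (internal olefins are inert), and the derived alanate captures formaldehyde with retention, giving the E olefin C3=C4 and C2 as CH2OH.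

Step 11
Reactants: 16 (2E,5S,6E,9E,11S)-5-(tert-butyldimethylsilyloxy)-3,7-dimethyl-11-(triethylsilyloxy)dodeca-2,6,9-trien-1-ol
Product: 17 (2E,5S,6E,9E,11S)-5-(tert-butyldimethylsilyloxy)-3,7-dimethyl-11-(triethylsilyloxy)dodeca-2,6,9-trienal
Conditions: MnO2, CH2Cl2, rt
Reagents that add atoms: none
Why: Selective allylic oxidation gives the enal without E/Z isomerisation or loss of the silyl ethers.

Step 12
Reactants: 17 (2E,5S,6E,9E,11S)-5-(tert-butyldimethylsilyloxy)-3,7-dimethyl-11-(triethylsilyloxy)dodeca-2,6,9-trienal; 18 methyl propiolate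
Product: 20 methyl (4S,5E,8S,9E,12E,14S)-8-(tert-butyldimethylsilyloxy)-4-hydroxy-6,10-dimethyl-14-(triethylsilyloxy)pentadeca-5,9,12-trien-2-ynoate, via methylzinc alkynylide 19 (not isolated)
Conditions: Me2Zn, 2,6-bis{[(R)-2-(hydroxydiphenylmethyl)pyrrolidin-1-yl]methyl}-4-methylphenol ((R,R)-ProPhenol, 20 mol%), Ph3P=O (40 mol%), toluene, 4 °C; then H2O
Reagents that add atoms: none
Why: Dinuclear zinc–ProPhenol alkynylation of an α,β-unsaturated aldehyde delivers the zinc acetylide of methyl propiolate 1,2 within the chiral pocket, here to the Re face of the enal, which sets C2 as S and installs C1, C15 and C16 in one operation.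

Step 13
Reactants: 20 methyl (4S,5E,8S,9E,12E,14S)-8-(tert-butyldimethylsilyloxy)-4-hydroxy-6,10-dimethyl-14-(triethylsilyloxy)pentadeca-5,9,12-trien-2-ynoate
Product: 22 (5R)-5-[(1E,4S,5E,8E,10S)-4-(tert-butyldimethylsilyloxy)-2,6-dimethyl-10-(triethylsilyloxy)undeca-1,5,8-trien-1-yl]furan-2(5H)-one, via Z-hydroxy enoate 21 (not isolated)
Conditions: H2 (1 atm), Pd/CaCO3 poisoned with Pb(OAc)2, quinoline, EtOAc, rt; then SiO2, CH2Cl2, rt
Reagents that add atoms: none
Why: Lindlar syn semihydrogenation of the electron-poor alkyne gives the Z γ-hydroxy enoate, which lactonises with loss of methanol to ring B as a butenolide; C2 is untouched and its descriptor changes to R only through the priority rules.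

Step 14
Reactants: 22 (5R)-5-[(1E,4S,5E,8E,10S)-4-(tert-butyldimethylsilyloxy)-2,6-dimethyl-10-(triethylsilyloxy)undeca-1,5,8-trien-1-yl]furan-2(5H)-one; 23 bis(phenylsulfonyl)methane
Product: 24 (4R,5S)-4-[bis(phenylsulfonyl)methyl]-5-[(1E,4S,5E,8E,10S)-4-(tert-butyldimethylsilyloxy)-2,6-dimethyl-10-(triethylsilyloxy)undeca-1,5,8-trien-1-yl]oxolan-2-one
Conditions: Cs2CO3 (0.3 equiv), MeCN, rt
Reagents that add atoms: none
Why: Michael addition of the bis(phenylsulfonyl)methanide to the butenolide occurs at C1 on the face opposite to the C2 alkenyl group, and reversibility also favours the trans-4,5-disubstituted lactone, so C1 is set as R relative to C2; excess pronucleophile caps the basicity of the medium to protect the C2–H.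

Step 15
Reactants: 24 (4R,5S)-4-[bis(phenylsulfonyl)methyl]-5-[(1E,4S,5E,8E,10S)-4-(tert-butyldimethylsilyloxy)-2,6-dimethyl-10-(triethylsilyloxy)undeca-1,5,8-trien-1-yl]oxolan-2-one
Product: 25 (4R,5S)-4-[bis(phenylsulfonyl)methyl]-5-[(1E,4S,5E,8E,10S)-4-(tert-butyldimethylsilyloxy)-10-hydroxy-2,6-dimethylundeca-1,5,8-trien-1-yl]oxolan-2-one
Conditions: pyridinium p-toluenesulfonate (cat.), MeOH/CH2Cl2, 0 °C
Reagents that add atoms: none
Why: Mild acid-catalysed methanolysis cleaves the triethylsilyl ether much faster than the tert-butyldimethylsilyl ether, freeing only the C12 allylic carbinol.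

Step 16
Reactants: 25 (4R,5S)-4-[bis(phenylsulfonyl)methyl]-5-[(1E,4S,5E,8E,10S)-4-(tert-butyldimethylsilyloxy)-10-hydroxy-2,6-dimethylundeca-1,5,8-trien-1-yl]oxolan-2-one
Product: 26 (4R,5S)-4-[bis(phenylsulfonyl)methyl]-5-[(1E,4S,5E)-4-(tert-butyldimethylsilyloxy)-7-{(2S,3S)-3-[(1S)-1-hydroxyethyl]oxiran-2-yl}-2,6-dimethylhepta-1,5-dien-1-yl]oxolan-2-one
Conditions: Ti(Oi-Pr)4 (0.3 equiv), L-(+)-diisopropyl tartrate (0.36 equiv), t-BuOOH, 4 Å MS, CH2Cl2, −20 °C
Reagents that add atoms: tert-butyl hydroperoxide, CC(C)(C)OO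
Why: Sharpless asymmetric epoxidation acts only on the free allylic alcohol; L-(+)-tartrate and the (S)-carbinol are the matched pair, so oxygen is delivered to the face that gives the (10S,11S) trans-epoxide (erythro epoxy alcohol), which fixes the C10 configuration of the target.

Step 17
Reactants: 26 (4R,5S)-4-[bis(phenylsulfonyl)methyl]-5-[(1E,4S,5E)-4-(tert-butyldimethylsilyloxy)-7-{(2S,3S)-3-[(1S)-1-hydroxyethyl]oxiran-2-yl}-2,6-dimethylhepta-1,5-dien-1-yl]oxolan-2-one
Product: 27 (4R,5S)-5-{(1E,4S,5E)-7-[(2S,3R)-3-acetyloxiran-2-yl]-4-(tert-butyldimethylsilyloxy)-2,6-dimethylhepta-1,5-dien-1-yl}-4-[bis(phenylsulfonyl)methyl]oxolan-2-one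
Conditions: Dess–Martin periodinane, NaHCO3, CH2Cl2, 0 °C to rt
Reagents that add atoms: none
Why: Buffered Dess–Martin oxidation converts the secondary carbinol into the methyl ketone without opening or epimerising the epoxide (the C11 descriptor becomes R only through the priority rules).

Step 18
Reactants: 27 (4R,5S)-5-{(1E,4S,5E)-7-[(2S,3R)-3-acetyloxiran-2-yl]-4-(tert-butyldimethylsilyloxy)-2,6-dimethylhepta-1,5-dien-1-yl}-4-[bis(phenylsulfonyl)methyl]oxolan-2-one
Product: 28 (4R,5S)-4-[bis(phenylsulfonyl)methyl]-5-{(1E,4S,5E)-4-(tert-butyldimethylsilyloxy)-2,6-dimethyl-7-[(2S,3S)-3-(prop-1-en-2-yl)oxiran-2-yl]hepta-1,5-dien-1-yl}oxolan-2-one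
Conditions: Ph3PCH3Br, KN(SiMe3)2, THF, −78 to 0 °C (3 equiv of ylide); then H2O
Reagents that add atoms: methyltriphenylphosphonium bromide, [Br-].C[P+](c1ccccc1)(c1ccccc1)c1ccccc1
Why: Wittig methylenation of the epoxy methyl ketone builds the isopropenyl group (C12=C13); one equivalent of ylide is taken up reversibly by the acidic C14–H, which is restored on work-up, and the lactone should not be attacked by the non-stabilised ylide at 0 °C.

Step 19
Reactants: 28 (4R,5S)-4-[bis(phenylsulfonyl)methyl]-5-{(1E,4S,5E)-4-(tert-butyldimethylsilyloxy)-2,6-dimethyl-7-[(2S,3S)-3-(prop-1-en-2-yl)oxiran-2-yl]hepta-1,5-dien-1-yl}oxolan-2-one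
Product: 29 bicyclic lactone (1R,2S,6S,10S;3E,7E,11E) with ring A closed, carrying C14(SO2Ph)2, free C10–OH, C6–OSi(t-Bu)Me2 and C15H2
Conditions: Pd(PPh3)4 (10 mol%), Ph2PCH2CH2PPh2 (10 mol%), THF, reflux, syringe-pump addition (final 0.002 M)
Reagents that add atoms: none
Why: Zerovalent palladium coordinates the isopropenyl group and ionises the strained allylic C11–O bond with inversion, giving a zwitterionic π-allylpalladium complex (C11–C12–C13) whose C10 alkoxide removes the acidic C14–H of the bis(phenylsulfonyl)methine; the carbanion, born next to its electrophile, attacks the CH2 terminus C13 and releases zerovalent palladium. This is the neutral Tsuji–Trost macrocyclisation of vinyl epoxides with sulfone-stabilised carbon pronucleophiles. Ring A closes as the 14-membered carbocycle by attack at the distal allyl terminus, the mode that places the new C11=C12 olefin inside the ring, and not as the 12-membered ring from attack at C11. No stereocentre is created: C10 keeps its S configuration from step 16 because its C–O bond is never broken, and C11 becomes sp2. The step needs distal regioselectivity (secured by the unhindered primary C13 against C11, which is flanked by the alkoxide-bearing C10 and faces a bulky tertiary carbanion), the E olefin (secured by syn/anti equilibration of the π-allyl complex toward the isomer with the C10 chain syn), chemoselective ionisation of the epoxide over the C2 allylic lactone C–O and the C6 allylic silyl ether (secured by ring strain and by the trisubstituted olefins next to those positions), and cyclisation over oligomerisation (secured by slow addition at high dilution).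

Step 20
Reactants: 29 bicyclic lactone with C14(SO2Ph)2, free C10–OH and C6–OSi(t-Bu)Me2
Product: 30 bicyclic lactone (1R,2S,6S,10S;3E,7E,11E) carrying C14(SO2Ph)2 and OSi(t-Bu)Me2 groups on C6 and C10
Conditions: t-BuMe2SiCl, imidazole, DMF, rt
Reagents that add atoms: tert-butyldimethylsilyl chloride, CC(C)(C)[Si](C)(C)Cl
Why: Silylation of the unhindered secondary allylic C10 alcohol removes the only acidic O–H before the reductive and strongly basic steps that follow.

Step 21
Reactants: 30 bicyclic lactone with C14(SO2Ph)2 and C6, C10 silyl ethers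
Product: 31 bicyclic lactone (1R,2R,6S,10S;3E,7E,11E) with C14H2, C15H2 and OSi(t-Bu)Me2 groups on C6 and C10
Conditions: 6% Na(Hg), Na2HPO4, MeOH/THF, −20 °C
Reagents that add atoms: none
Why: Reductive desulfonylation by electron transfer from sodium amalgam cleaves both C14–S bonds in turn, the phosphate buffer keeping methoxide from opening the lactone, and C1 next to C14 is not epimerisable.

Step 22
Reactants: 31 bicyclic lactone with C14H2 and C6, C10 silyl ethers
Product: 33 bicyclic lactone bearing CH2NMe2 on C15 (C6 and C10 OSi(t-Bu)Me2; C15 epimers), via lithium enolate 32 (not isolated)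
Conditions: LiN(i-Pr)2, THF, −78 °C; CH2=NMe2+ I−, −78 °C to rt
Reagents that add atoms: N,N-dimethylmethyleneiminium iodide (Eschenmoser's salt), [I-].C=[N+](C)C
Why: The lithium enolate of the γ-lactone (only C15 bears α-hydrogens) is aminomethylated by the iminium salt in a Mannich reaction; the C15 configuration is irrelevant because it is removed in step 23.

Step 23
Reactants: 33 bicyclic lactone bearing CH2NMe2 on C15
Product: 35 6,10-bis-O-(tert-butyldimethylsilyl) derivative of the C15=C17 methylene lactone, via trimethylammonium iodide 34 (not isolated)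
Conditions: MeI, MeOH, rt; then NaHCO3 (aq.), CH2Cl2, rt
Reagents that add atoms: none
Why: Exhaustive methylation turns the amine into a leaving group and mild base effects E1cB elimination to the exocyclic C15=C17 olefin without epimerising C1.

Step 24
Reactants: 35 6,10-bis-O-(tert-butyldimethylsilyl) methylene lactone
Product: 36 6,10-diol of the methylene lactone (1R,2S,6S,10S;3E,7E,11E)
Conditions: HF·pyridine, pyridine, THF, 0 °C to rt
Reagents that add atoms: none
Why: Buffered fluoride cleaves both secondary silyl ethers under weakly acidic conditions that leave the α-methylene lactone and the allylic carbinols intact.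

Step 25
Reactants: 36 6,10-diol of the methylene lactone
Product: 37 target, (1R,2S,6S,10S;3E,7E,11E)-6,10-diacetoxy-4,8,12-trimethyl ring A fused to the α-methylene γ-lactone (CID11069750)
Conditions: Ac2O, pyridine, 4-(dimethylamino)pyridine (cat.), CH2Cl2, rt
Reagents that add atoms: acetic anhydride, CC(=O)OC(C)=O
Why: Nucleophile-catalysed O-acylation of both secondary allylic alcohols proceeds with retention at C6 and C10 and should give the target.

**Compound list**

1 | prenyl acetate | CC(C)=CCOC(C)=O | starting material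
2 | (2E)-4-hydroxy-3-methylbut-2-en-1-yl acetate | CC(=O)OC/C=C(\C)CO | intermediate
3 | (2E)-4-bromo-3-methylbut-2-en-1-yl acetate | CC(=O)OC/C=C(\C)CBr | intermediate
4 | (S)-but-3-yn-2-ol | C[C@H](O)C#C | starting material
5 | (S)-(but-3-yn-2-yloxy)triethylsilane | C[C@H](O[Si](CC)(CC)CC)C#C | intermediate
6 | triethyl{[(2S,3E)-4-(4,4,5,5-tetramethyl-1,3,2-dioxaborolan-2-yl)but-3-en-2-yl]oxy}silane | C[C@H](O[Si](CC)(CC)CC)/C=C/B1OC(C)(C)C(C)(C)O1 | intermediate
7 | (2E,5E,7S)-3-methyl-7-(triethylsilyloxy)octa-2,5-dien-1-yl acetate | CC(=O)OC/C=C(\C)C/C=C/[C@H](C)O[Si](CC)(CC)CC | intermediate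
8 | (2E,5E,7S)-3-methyl-7-(triethylsilyloxy)octa-2,5-dien-1-ol | OC/C=C(\C)C/C=C/[C@H](C)O[Si](CC)(CC)CC | intermediate
9 | (2E,5E,7S)-3-methyl-7-(triethylsilyloxy)octa-2,5-dienal | O=C/C=C(\C)C/C=C/[C@H](C)O[Si](CC)(CC)CC | intermediate
10 | allenylboronic acid pinacol ester | C=C=CB1OC(C)(C)C(C)(C)O1 | starting material
11 | pinacol borate ester of 12 (O-boryl homopropargylic alcohol) | C#CC[C@H](OB1OC(C)(C)C(C)(C)O1)/C=C(\C)C/C=C/[C@H](C)O[Si](CC)(CC)CC | intermediate (not isolated)
12 | (4S,5E,8E,10S)-6-methyl-10-(triethylsilyloxy)undeca-5,8-dien-1-yn-4-ol | C#CC[C@H](O)/C=C(\C)C/C=C/[C@H](C)O[Si](CC)(CC)CC | intermediate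
13 | tert-butyldimethyl{[(4S,5E,8E,10S)-6-methyl-10-(triethylsilyloxy)undeca-5,8-dien-1-yn-4-yl]oxy}silane | C#CC[C@H](O[Si](C)(C)C(C)(C)C)/C=C(\C)C/C=C/[C@H](C)O[Si](CC)(CC)CC | intermediate
14 | (E)-alkenyldimethylalane from carboalumination of 13 (Al on C3, methyl on C4) | C[Al](C)/C=C(\C)C[C@H](O[Si](C)(C)C(C)(C)C)/C=C(\C)C/C=C/[C@H](C)O[Si](CC)(CC)CC | intermediate (not isolated)
15 | lithium butyl(alkenyl)dimethylalanate from 14 | [Li+].CCCC[Al-](C)(C)/C=C(\C)C[C@H](O[Si](C)(C)C(C)(C)C)/C=C(\C)C/C=C/[C@H](C)O[Si](CC)(CC)CC | intermediate (not isolated)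
16 | (2E,5S,6E,9E,11S)-5-(tert-butyldimethylsilyloxy)-3,7-dimethyl-11-(triethylsilyloxy)dodeca-2,6,9-trien-1-ol | OC/C=C(\C)C[C@H](O[Si](C)(C)C(C)(C)C)/C=C(\C)C/C=C/[C@H](C)O[Si](CC)(CC)CC | intermediate
17 | (2E,5S,6E,9E,11S)-5-(tert-butyldimethylsilyloxy)-3,7-dimethyl-11-(triethylsilyloxy)dodeca-2,6,9-trienal | O=C/C=C(\C)C[C@H](O[Si](C)(C)C(C)(C)C)/C=C(\C)C/C=C/[C@H](C)O[Si](CC)(CC)CC | intermediate
18 | methyl propiolate | C#CC(=O)OC | starting material
19 | methylzinc alkynylide of methyl propiolate | C[Zn]C#CC(=O)OC | intermediate (not isolated)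
20 | methyl (4S,5E,8S,9E,12E,14S)-8-(tert-butyldimethylsilyloxy)-4-hydroxy-6,10-dimethyl-14-(triethylsilyloxy)pentadeca-5,9,12-trien-2-ynoate | COC(=O)C#C[C@@H](O)/C=C(\C)C[C@H](O[Si](C)(C)C(C)(C)C)/C=C(\C)C/C=C/[C@H](C)O[Si](CC)(CC)CC | intermediate
21 | methyl (2Z,4R,5E,8S,9E,12E,14S)-8-(tert-butyldimethylsilyloxy)-4-hydroxy-6,10-dimethyl-14-(triethylsilyloxy)pentadeca-2,5,9,12-tetraenoate | COC(=O)/C=C\[C@@H](O)/C=C(\C)C[C@H](O[Si](C)(C)C(C)(C)C)/C=C(\C)C/C=C/[C@H](C)O[Si](CC)(CC)CC | intermediate (not isolated)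
22 | (5R)-5-[(1E,4S,5E,8E,10S)-4-(tert-butyldimethylsilyloxy)-2,6-dimethyl-10-(triethylsilyloxy)undeca-1,5,8-trien-1-yl]furan-2(5H)-one | O=C1C=C[C@H](/C=C(\C)C[C@H](O[Si](C)(C)C(C)(C)C)/C=C(\C)C/C=C/[C@H](C)O[Si](CC)(CC)CC)O1 | intermediate
23 | bis(phenylsulfonyl)methane | O=S(=O)(CS(=O)(=O)c1ccccc1)c1ccccc1 | starting material
24 | (4R,5S)-4-[bis(phenylsulfonyl)methyl]-5-[(1E,4S,5E,8E,10S)-4-(tert-butyldimethylsilyloxy)-2,6-dimethyl-10-(triethylsilyloxy)undeca-1,5,8-trien-1-yl]oxolan-2-one | O=S(=O)(c1ccccc1)C([C@@H]2CC(=O)O[C@H]2/C=C(\C)C[C@H](O[Si](C)(C)C(C)(C)C)/C=C(\C)C/C=C/[C@H](C)O[Si](CC)(CC)CC)S(=O)(=O)c1ccccc1 | intermediate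
25 | (4R,5S)-4-[bis(phenylsulfonyl)methyl]-5-[(1E,4S,5E,8E,10S)-4-(tert-butyldimethylsilyloxy)-10-hydroxy-2,6-dimethylundeca-1,5,8-trien-1-yl]oxolan-2-one | O=S(=O)(c1ccccc1)C([C@@H]2CC(=O)O[C@H]2/C=C(\C)C[C@H](O[Si](C)(C)C(C)(C)C)/C=C(\C)C/C=C/[C@H](C)O)S(=O)(=O)c1ccccc1 | intermediate
26 | (4R,5S)-4-[bis(phenylsulfonyl)methyl]-5-[(1E,4S,5E)-4-(tert-butyldimethylsilyloxy)-7-{(2S,3S)-3-[(1S)-1-hydroxyethyl]oxiran-2-yl}-2,6-dimethylhepta-1,5-dien-1-yl]oxolan-2-one | O=S(=O)(c1ccccc1)C([C@@H]2CC(=O)O[C@H]2/C=C(\C)C[C@H](O[Si](C)(C)C(C)(C)C)/C=C(\C)C[C@@H]3O[C@H]3[C@H](C)O)S(=O)(=O)c1ccccc1 | intermediate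
27 | (4R,5S)-5-{(1E,4S,5E)-7-[(2S,3R)-3-acetyloxiran-2-yl]-4-(tert-butyldimethylsilyloxy)-2,6-dimethylhepta-1,5-dien-1-yl}-4-[bis(phenylsulfonyl)methyl]oxolan-2-one | O=S(=O)(c1ccccc1)C([C@@H]2CC(=O)O[C@H]2/C=C(\C)C[C@H](O[Si](C)(C)C(C)(C)C)/C=C(\C)C[C@@H]3O[C@H]3C(C)=O)S(=O)(=O)c1ccccc1 | intermediate
28 | (4R,5S)-4-[bis(phenylsulfonyl)methyl]-5-{(1E,4S,5E)-4-(tert-butyldimethylsilyloxy)-2,6-dimethyl-7-[(2S,3S)-3-(prop-1-en-2-yl)oxiran-2-yl]hepta-1,5-dien-1-yl}oxolan-2-one (key-step precursor) | O=S(=O)(c1ccccc1)C([C@@H]2CC(=O)O[C@H]2/C=C(\C)C[C@H](O[Si](C)(C)C(C)(C)C)/C=C(\C)C[C@@H]3O[C@H]3C(C)=C)S(=O)(=O)c1ccccc1 | intermediate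
29 | bicyclic lactone (1R,2S,6S,10S; 3E,7E,11E): ring A closed, C14(SO2Ph)2, C10–OH, C6–OSi(t-Bu)Me2, C15H2 (key-step product) | C1C(=O)O[C@H]2/C=C(\C)C[C@H](O[Si](C)(C)C(C)(C)C)/C=C(\C)C[C@H](O)/C=C(\C)CC(S(=O)(=O)c3ccccc3)(S(=O)(=O)c3ccccc3)[C@H]12 | intermediate
30 | C10 tert-butyldimethylsilyl ether of 29 | C1C(=O)O[C@H]2/C=C(\C)C[C@H](O[Si](C)(C)C(C)(C)C)/C=C(\C)C[C@H](O[Si](C)(C)C(C)(C)C)/C=C(\C)CC(S(=O)(=O)c3ccccc3)(S(=O)(=O)c3ccccc3)[C@H]12 | intermediate
31 | desulfonylated bicyclic lactone (C14H2; C6 and C10 OSi(t-Bu)Me2) | C1C(=O)O[C@H]2/C=C(\C)C[C@H](O[Si](C)(C)C(C)(C)C)/C=C(\C)C[C@H](O[Si](C)(C)C(C)(C)C)/C=C(\C)CC[C@H]12 | intermediate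
32 | lithium enolate of 31 (C15=C16–OLi) | C1=C(O[Li])O[C@H]2/C=C(\C)C[C@H](O[Si](C)(C)C(C)(C)C)/C=C(\C)C[C@H](O[Si](C)(C)C(C)(C)C)/C=C(\C)CC[C@H]12 | intermediate (not isolated)
33 | C15-(dimethylaminomethyl) lactone (C15 epimers) | CN(C)CC1C(=O)O[C@H]2/C=C(\C)C[C@H](O[Si](C)(C)C(C)(C)C)/C=C(\C)C[C@H](O[Si](C)(C)C(C)(C)C)/C=C(\C)CC[C@H]12 | intermediate
34 | C15-(trimethylammoniomethyl) lactone iodide | [I-].C[N+](C)(C)CC1C(=O)O[C@H]2/C=C(\C)C[C@H](O[Si](C)(C)C(C)(C)C)/C=C(\C)C[C@H](O[Si](C)(C)C(C)(C)C)/C=C(\C)CC[C@H]12 | intermediate (not isolated)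
35 | α-methylene lactone with C6 and C10 OSi(t-Bu)Me2 | C=C1C(=O)O[C@H]2/C=C(\C)C[C@H](O[Si](C)(C)C(C)(C)C)/C=C(\C)C[C@H](O[Si](C)(C)C(C)(C)C)/C=C(\C)CC[C@H]12 | intermediate
36 | α-methylene lactone 6,10-diol | C=C1C(=O)O[C@H]2/C=C(\C)C[C@H](O)/C=C(\C)C[C@H](O)/C=C(\C)CC[C@H]12 | intermediate
37 | target: (1R,2S,6S,10S; 3E,7E,11E)-6,10-diacetoxy α-methylene lactone (CID11069750) | C=C1C(=O)O[C@H]2/C=C(\C)C[C@H](OC(C)=O)/C=C(\C)C[C@H](OC(C)=O)/C=C(\C)CC[C@H]12 | target

**Step count and risks**

Total step count: 25. Longest linear sequence: 23 steps (1, 2, 5–25; the two-step branch 3–4 joins at step 5 and is equally long).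

Steps most likely to fail:

1. Step 19 (ring A closure). The ring closure may be outrun by oligomerisation or by attack at the internal allyl terminus C11. The π-allyl alkoxide may also collapse by β-hydride loss toward a C10 ketone or dienol before the hindered C14–H is transferred, and part of the material may leak to the Z olefin. The fallback sets out from 28 and returns at 30. Pd(PPh3)4 with acetic acid in THF should add acetate to C13 of the same π-allyl complex, the acid quenching the alkoxide, to give the (E)-C10-hydroxy C13-acetate F1, which is purified as the E isomer. Silylation (t-BuMe2SiCl, imidazole) gives the C10 silyl ether F2. NaH converts it into the sodium bis(phenylsulfonyl)methanide F3, which is added slowly to Pd(PPh3)4/Ph2PCH2CH2PPh2 in refluxing THF; this classical Tsuji–Trost macrocyclisation of an allylic acetate with a preformed carbanion should give 30 directly. The olefin geometry is then fixed before ring closure, no alkoxide is present, and the bulky silyl ether shields C11.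

2. Step 14 (Michael addition). The hindered, highly stabilised carbanion may add slowly and reversibly, and forcing with more base or heat would remove the doubly activated C2–H, eroding the C2 configuration through the 2-oxidofuran or moving the olefin. The fallback sets out from 22 and returns at 24. Bis(phenylthio)methane is lithiated with n-BuLi to [bis(phenylthio)methyl]lithium F4, which should add 1,4 to 22 irreversibly at −78 °C in THF, anti to the C2 substituent, to give the trans dithioacetal lactone F5. Chemoselective sulfur oxidation ((NH4)6Mo7O24·4H2O (cat.), H2O2, EtOH, 0 °C), which spares isolated olefins, then gives 24.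

3. Step 12 (alkynylation). Facial selectivity may be poor on an α-unsubstituted, β,β-disubstituted enal, giving C2 epimers, and methyl propiolate may oligomerise under the zinc base. The fallback sets out from 17 and 18 and returns at 20. Methyl propiolate is deprotonated with LiN(SiMe3)2 at −78 °C to lithium methyl propiolate F6, which adds to 17 to give the C2-epimeric carbinols F7. MnO2 oxidation gives the ynone F8. Midland reduction with B-isopinocampheyl-9-borabicyclo[3.3.1]nonane from (−)-α-pinene, in which the alkynyl group acts as the small substituent, should return the 4S carbinol 20.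

Further compounds
F1 | step 19 | (E)-C10-hydroxy C13-acetate of the seco-lactone (C6 OSi(t-Bu)Me2, C14H(SO2Ph)2) | O=S(=O)(c1ccccc1)C([C@@H]2CC(=O)O[C@H]2/C=C(\C)C[C@H](O[Si](C)(C)C(C)(C)C)/C=C(\C)C[C@H](O)/C=C(\C)COC(C)=O)S(=O)(=O)c1ccccc1
F2 | step 19 | C10 tert-butyldimethylsilyl ether of F1 | O=S(=O)(c1ccccc1)C([C@@H]2CC(=O)O[C@H]2/C=C(\C)C[C@H](O[Si](C)(C)C(C)(C)C)/C=C(\C)C[C@H](O[Si](C)(C)C(C)(C)C)/C=C(\C)COC(C)=O)S(=O)(=O)c1ccccc1
F3 | step 19 | sodium bis(phenylsulfonyl)methanide of F2 | [Na+].O=S(=O)(c1ccccc1)[C-]([C@@H]2CC(=O)O[C@H]2/C=C(\C)C[C@H](O[Si](C)(C)C(C)(C)C)/C=C(\C)C[C@H](O[Si](C)(C)C(C)(C)C)/C=C(\C)COC(C)=O)S(=O)(=O)c1ccccc1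
F4 | step 14 | [bis(phenylthio)methyl]lithium | [Li]C(Sc1ccccc1)Sc1ccccc1
F5 | step 14 | (4R,5S)-4-[bis(phenylthio)methyl] analogue of 24 | C(Sc1ccccc1)(Sc1ccccc1)[C@@H]2CC(=O)O[C@H]2/C=C(\C)C[C@H](O[Si](C)(C)C(C)(C)C)/C=C(\C)C/C=C/[C@H](C)O[Si](CC)(CC)CC
F6 | step 12 | lithium methyl propiolate | [Li]C#CC(=O)OC
F7 | step 12 | C2-epimeric mixture of 20 | COC(=O)C#CC(O)/C=C(\C)C[C@H](O[Si](C)(C)C(C)(C)C)/C=C(\C)C/C=C/[C@H](C)O[Si](CC)(CC)CC
F8 | step 12 | methyl (5E,8S,9E,12E,14S)-8-(tert-butyldimethylsilyloxy)-6,10-dimethyl-4-oxo-14-(triethylsilyloxy)pentadeca-5,9,12-trien-2-ynoate | COC(=O)C#CC(=O)/C=C(\C)C[C@H](O[Si](C)(C)C(C)(C)C)/C=C(\C)C/C=C/[C@H](C)O[Si](CC)(CC)CC
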